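The easy step first: E is counted with J in it, so the sum asked for is the E column itself, and its ceiling is 100 % of the Z charged. What remains is how fast the flask climbs towards that ceiling.

in all of them: Q 100 mM (held)

|  | Z | remark | time |
|---|---|---|---|
| south-east | 2 M | the very flask that is asked about, followed so far |  |
| west | 1 M | run made earlier |  |
| flask | 2.0 M |  | 2.5 h |

south-east run (percent of the Z charged)

| time / min | E / % | J / % |
|---|---|---|
| 4.00 | 0.5 | 0 |
| 10.0 | 0 | 0 |
| 20.0 | 1.0 | 1.5 |
| 30.0 | 1.9 | 1.9 |

west run (percent of the Z charged)

| time / h | E / % | J / % |
|---|---|---|
| 0.333 | 2.4 | 2.0 |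
| 0.833 | 8.9 | 6.9 |
| 1.50 | 18.8 | 14.6 |
| 2.50 | 34.1 | 26.6 |

(each reading ± 0.5 percentage points)

- for E the J are counted in
- as a solid, counted per litre of solution: Z
- at the start none of Z is in solution
- at the start none of Q is in solution
- L is what Z becomes in solution
- L means what is dissolved; the solid is not counted in it

1. E and J together at 2.5 h, in percent of the Z charged
2. concentration of L in solution at 15 min, in percent of saturation
3. the change that raises the amount of E and J together at 2.5 h, in percent of the Z charged most ("none" if none brings more than 2 percentage points) (Monday's / Tuesday's / Sunday's / Wednesday's / none)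
4. amount of E and J together at 2.5 h, in percent of the Z charged, after Sunday's

- Monday's: doubling the dissolution coefficient of Z, all else as stated
- Tuesday's: doubling the transfer coefficient of Q, all else as stated
- Sunday's: doubling the saturation concentration of Q, all else as stated
- Wednesday's: doubling the solubility of Z, all else as stated

In the west flask, c(E) rises by 0.153 M h⁻¹ between its last two readings. This slope of c(E) against time on the straight part of the curve is what we carry, the plateau rate. But is the curve still steepening? The interval before gives 0.148 M h⁻¹, and a scatter of 0.5 percentage points per reading does not separate the two slopes. Traced back, the line meets zero at a lag of 0.271 h.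

Yet that rate comes from 1 M of Z, and our flask has 2.0 M. The south-east run, the early part of this flask, shows 0.0380 M of E at 30.0 min, and the west line gives 0.0350 M, within a scatter of 0.0100 M. So we take the rate as zero order in the charge.

That reading is early, though, and the line could bend later. The west flask still kept its slope with 0.659 M of its charge not yet E, and our flask will have more than that, 1.66 M, at 2.5 h. We therefore commit to 17.1 %, and the line would meet the ceiling at a run-out time of 13.3 h. Both runs share 100 mM of Q, so they give us no reckoning of our own for Q's effect.

The forecast gives 17 % (15.5 % to 18.5 %), L at 75 % of saturation, Sunday's as the best change and 31 % after it, holding that “the rate doesn't depend on the solid charged”.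

The flask gives 17.0 %, L at 50.9 % of saturation at 15 min, and Sunday's as the best change, worth 15 points, with 32.2 % after it.

    L + X → E (k = 0.00170 M⁻¹ s⁻¹)
    Z ⇌ L, rate k2*(cs2 - [L]) while solid is left; crystals form when [L] > cs2 (solubility = 0.770 M, k = 8.20 × 10⁻⁴ s⁻¹)
    Q ⇌ X, rate k3*(csat - [X]) (kL = 0.00110 s⁻¹)
    X + E ⇌ J, settled at all times (K = 110 M⁻¹)

This flask is not at rest at 2.5 h, for 83 % of its Z still stands as solid or L. The plateau rate gives 36.2 % at 5.00 h, and the flask holds 35.4 %. For a neighbour flask with 1.2 M of Z at 2.5 h it gives 28.4 %, and that flask holds 28.3 %. At ten times the time, 25.0 h, which is later than the run-out time of 13.3 h, Z stands at 0 % and E and J together at >99.9 %, with J at 91.6 %.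

(The numbers in the tables stem from a simulated flask with made-up constants.)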